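**Plan**
1. Retrosynthesis: after unmasking O5 and O4' (benzyl ethers), ring C is opened at three bonds, C4a–C4, C4–C3 and O1–C2. This leaves a ring-A iodophenol, carbon monoxide (C4 and its oxygen) and a ring-B arylacetylene (C3, C2, C1'–C6').
2. Enabling feature: C4a is the only ring-A carbon without oxygen. It sits between C5–O and C8a–O1, while C6, C7 and C8 all carry OMe, so ring A is a 4,5,6-trimethoxyresorcinol with a mirror plane through C4a and C7. Its two resorcinol oxygens are interchangeable and its single C–H is exactly where the iodide is needed.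
3. Forward: rings A and B are bought as 1,2,3-trimethoxybenzene and syringaldehyde. Ring A gains its two extra oxygens one at a time (Br to OH twice, with benzylation in between) and then iodine. Ring B is benzylated and homologated to the alkyne.
4. Ring C is the only ring built. It arises in one operation from the three components, and hydrogenolysis of both benzyl ethers ends the route.
5. Stereochemistry: the target is flat and has no stereogenic element, so nothing has to be set or preserved.

Key step: step 8

Remark on the chemistry: the target SMILES carries no stereodescriptor and the molecule has no stereocentre, axis or configurable double bond. The achiral compound itself is therefore taken as the goal.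

**Step 1**
Reactants: 1 1,2,3-trimethoxybenzene
Product: 2 1,5-dibromo-2,3,4-trimethoxybenzene
Conditions: NBS (2.1 equiv), MeCN, 0 °C → rt
Reagents that add atoms: N-bromosuccinimide, O=C1CCC(=O)N1Br
Why: Electrophilic aromatic bromination, in which each outer methoxy group activates the position ortho to itself and para to the other outer methoxy group, whereas C5 is para only to the central methoxy group that is twisted out of conjugation, so both bromines should enter at C4 and C6 and leave the C–H between them untouched.

**Step 2**
Reactants: 2 1,5-dibromo-2,3,4-trimethoxybenzene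
Product: 5 5-bromo-2,3,4-trimethoxyphenol, via aryllithium 3 (not isolated), via dimethyl arylboronate 4 (not isolated)
Conditions: n-BuLi (1.0 equiv), THF, −78 °C; B(OMe)3, −78 °C → rt; AcOH (1.5 equiv), 30% aq H2O2 (1.2 equiv), 0 °C → rt
Reagents that add atoms: hydrogen peroxide, OO (phenol oxygen of 5); for the intermediates only: n-butyllithium, [Li]CCCC (Li of 3); trimethyl borate, COB(OC)OC (B(OMe)2 of 4)
Why: Bromine–lithium exchange should stop after one of the two equivalent bromines because a second exchange would build a dianion, and borate trapping followed by the peroxide-induced 1,2-aryl shift from boron to oxygen (boronate oxidation) turns C–Li into C–OH.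

**Step 3**
Reactants: 5 5-bromo-2,3,4-trimethoxyphenol
Product: 6 1-(benzyloxy)-5-bromo-2,3,4-trimethoxybenzene
Conditions: BnBr, K2CO3, DMF, rt
Reagents that add atoms: benzyl bromide, BrCc1ccccc1
Why: Williamson ether synthesis on the only OH present, which marks the oxygen that becomes O5 and differentiates the two ring-A oxygens without a statistical monoprotection.

**Step 4**
Reactants: 6 1-(benzyloxy)-5-bromo-2,3,4-trimethoxybenzene
Product: 9 5-(benzyloxy)-2,3,4-trimethoxyphenol, via aryllithium 7 (not isolated), via dimethyl arylboronate 8 (not isolated)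
Conditions: n-BuLi (1.05 equiv), THF, −78 °C; B(OMe)3, −78 °C → rt; AcOH (1.5 equiv), 30% aq H2O2 (1.2 equiv), 0 °C → rt
Reagents that add atoms: hydrogen peroxide, OO (phenol oxygen of 9); for the intermediates only: n-butyllithium, [Li]CCCC (Li of 7); trimethyl borate, COB(OC)OC (B(OMe)2 of 8)
Why: The same exchange–borylation–oxidation sequence applies to the remaining bromide, since at −78 °C exchange is far faster than benzylic deprotonation of the ether, and near-stoichiometric peroxide in weakly acidic THF should spare the electron-rich ring.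

**Step 5**
Reactants: 9 5-(benzyloxy)-2,3,4-trimethoxyphenol
Product: 10 3-(benzyloxy)-2-iodo-4,5,6-trimethoxyphenol
Conditions: NIS (1.05 equiv), MeCN, 0 °C, dark
Reagents that add atoms: N-iodosuccinimide, O=C1CCC(=O)N1I
Why: Electrophilic aromatic iodination of an activated phenol, in which the only ring-A C–H lies ortho to both OH and OBn and the phenyl ring of the benzyl group is far less nucleophilic, so only one monoiodide can form.

**Step 6**
Reactants: 11 syringaldehyde (4-hydroxy-3,5-dimethoxybenzaldehyde)
Product: 12 4-(benzyloxy)-3,5-dimethoxybenzaldehyde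
Conditions: BnBr, K2CO3, DMF, 60 °C
Reagents that add atoms: benzyl bromide, BrCc1ccccc1
Why: Williamson ether synthesis on the acidic, aldehyde-conjugated phenol, giving a protecting group that leaves in the same final operation as the one on O5.

**Step 7**
Reactants: 12 4-(benzyloxy)-3,5-dimethoxybenzaldehyde
Product: 14 2-(benzyloxy)-5-ethynyl-1,3-dimethoxybenzene, via diazoalkene 13 (not isolated)
Conditions: dimethyl (1-diazo-2-oxopropyl)phosphonate (1.3 equiv), K2CO3 (2 equiv), MeOH, rt
Reagents that add atoms: dimethyl (1-diazo-2-oxopropyl)phosphonate, COP(=O)(OC)C(=[N+]=[N-])C(C)=O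
Why: Seyferth–Gilbert homologation in the Ohira–Bestmann form, where methanolysis of the reagent frees the diazomethylphosphonate anion, this olefinates the non-enolisable aldehyde to diazoalkene 13, and loss of N2 with a 1,2-hydrogen shift gives the terminal alkyne under conditions harmless to the benzyl ether.

**Step 8**
Reactants: 10 3-(benzyloxy)-2-iodo-4,5,6-trimethoxyphenol; 14 2-(benzyloxy)-5-ethynyl-1,3-dimethoxybenzene (1.3 equiv); 15 carbon monoxide
Product: 18 5-(benzyloxy)-2-[4-(benzyloxy)-3,5-dimethoxyphenyl]-6,7,8-trimethoxy-4H-chromen-4-one, via ynone 16 (not isolated), via enaminone 17 (not isolated)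
Conditions: PdCl2(dppf) (5 mol %), CO (20 bar), Et2NH, 120 °C, autoclave, no copper
Reagents that add atoms: carbon monoxide 15, [C-]#[O+] (C4 and its oxygen); diethylamine, CCNCC (NEt2 group of 17 only, lost again on ring closure)
Why: Pd(0) inserts into the C–I bond of 10, CO migrates in to give a catalyst-bound aroylpalladium iodide, and this takes up the amine-deprotonated alkyne 14 and reductively eliminates to ynone 16, which creates C4a–C4 and C4–C3. The closest known reaction type is the carbonylative Sonogashira annulation of ortho-iodophenols with terminal arylacetylenes to flavones, used here on a more crowded and more electron-rich iodide. Diethylamine then adds in conjugate fashion to 16 to give enaminone 17, and the phenol oxygen attacks the amine-bearing carbon and expels diethylamine, so ring C closes through O1–C2 by a six-membered addition–elimination (formally 6-endo). No stereocentre is formed. The step needs pyranone rather than five-membered aurone closure, which is secured because C2 is the only electrophilic carbon left in 17; it needs carbonylation to outrun direct alkynylation, which CO pressure, the absence of copper and the ready CO insertion expected of an electron-rich, doubly ortho-substituted arylpalladium should provide; and amide formation should be held back because the two ortho substituents shield the acyl carbon from the bulky secondary amine. Regiochemistry is not at issue, since only one oxygen next to C4a is free in 10 and the benzylated one necessarily becomes O5.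

**Step 9**
Reactants: 18 5-(benzyloxy)-2-[4-(benzyloxy)-3,5-dimethoxyphenyl]-6,7,8-trimethoxy-4H-chromen-4-one
Product: 19 5-hydroxy-2-(4-hydroxy-3,5-dimethoxyphenyl)-6,7,8-trimethoxy-4H-chromen-4-one (5,4'-dihydroxy-6,7,8,3',5'-pentamethoxyflavone)
Conditions: H2 (1 atm), 10% Pd/C, EtOAc–MeOH, rt
Reagents that add atoms: none
Why: Catalytic hydrogenolysis cleaves both benzylic C–O bonds, while at 1 atm and rt the C2=C3 bond of the conjugated pyranone and the aryl methyl ethers should stay intact, and the freed 5-OH is held by a hydrogen bond to the C4 carbonyl.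

**Compound list**
1 | 1,2,3-trimethoxybenzene | COc1cccc(OC)c1OC | starting material
2 | 1,5-dibromo-2,3,4-trimethoxybenzene | COc1c(Br)cc(Br)c(OC)c1OC | intermediate
3 | (5-bromo-2,3,4-trimethoxyphenyl)lithium | COc1c([Li])cc(Br)c(OC)c1OC | intermediate
4 | dimethyl (5-bromo-2,3,4-trimethoxyphenyl)boronate | COB(OC)c1cc(Br)c(OC)c(OC)c1OC | intermediate
5 | 5-bromo-2,3,4-trimethoxyphenol | COc1c(O)cc(Br)c(OC)c1OC | intermediate
6 | 1-(benzyloxy)-5-bromo-2,3,4-trimethoxybenzene | COc1c(OCc2ccccc2)cc(Br)c(OC)c1OC | intermediate
7 | [5-(benzyloxy)-2,3,4-trimethoxyphenyl]lithium | COc1c(OCc2ccccc2)cc([Li])c(OC)c1OC | intermediate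
8 | dimethyl [5-(benzyloxy)-2,3,4-trimethoxyphenyl]boronate | COB(OC)c1cc(OCc2ccccc2)c(OC)c(OC)c1OC | intermediate
9 | 5-(benzyloxy)-2,3,4-trimethoxyphenol | COc1c(O)cc(OCc2ccccc2)c(OC)c1OC | intermediate
10 | 3-(benzyloxy)-2-iodo-4,5,6-trimethoxyphenol | COc1c(O)c(I)c(OCc2ccccc2)c(OC)c1OC | intermediate
11 | syringaldehyde (4-hydroxy-3,5-dimethoxybenzaldehyde) | COc1cc(C=O)cc(OC)c1O | starting material
12 | 4-(benzyloxy)-3,5-dimethoxybenzaldehyde | COc1cc(C=O)cc(OC)c1OCc1ccccc1 | intermediate
13 | 2-(benzyloxy)-5-(2-diazoethenyl)-1,3-dimethoxybenzene | COc1cc(C=C=[N+]=[N-])cc(OC)c1OCc1ccccc1 | intermediate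
14 | 2-(benzyloxy)-5-ethynyl-1,3-dimethoxybenzene | C#Cc1cc(OC)c(OCc2ccccc2)c(OC)c1 | intermediate
15 | carbon monoxide | [C-]#[O+] | starting material
16 | 1-[2-(benzyloxy)-6-hydroxy-3,4,5-trimethoxyphenyl]-3-[4-(benzyloxy)-3,5-dimethoxyphenyl]prop-2-yn-1-one | COc1c(O)c(C(=O)C#Cc2cc(OC)c(OCc3ccccc3)c(OC)c2)c(OCc2ccccc2)c(OC)c1OC | intermediate
17 | (E)-1-[2-(benzyloxy)-6-hydroxy-3,4,5-trimethoxyphenyl]-3-[4-(benzyloxy)-3,5-dimethoxyphenyl]-3-(diethylamino)prop-2-en-1-one (push–pull alkene, geometry labile and without consequence) | COc1c(O)c(C(=O)/C=C(/N(CC)CC)c2cc(OC)c(OCc3ccccc3)c(OC)c2)c(OCc2ccccc2)c(OC)c1OC | intermediate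
18 | 5-(benzyloxy)-2-[4-(benzyloxy)-3,5-dimethoxyphenyl]-6,7,8-trimethoxy-4H-chromen-4-one | COc1cc(-c2cc(=O)c3c(OCc4ccccc4)c(OC)c(OC)c(OC)c3o2)cc(OC)c1OCc1ccccc1 | intermediate
19 | 5-hydroxy-2-(4-hydroxy-3,5-dimethoxyphenyl)-6,7,8-trimethoxy-4H-chromen-4-one (achiral) | COc1cc(-c2cc(=O)c3c(O)c(OC)c(OC)c(OC)c3o2)cc(OC)c1O | target

**Total step count:** 9 steps.
**Longest linear sequence:** 7 steps (steps 1–5, 8, 9). The alkyne branch (steps 6 and 7) joins at step 8.

**Steps most likely to fail**

1. Step 8.
   - What may go wrong: oxidative addition at the doubly ortho-substituted, electron-rich C–I bond may be slow. Iodine may be lost reductively by hydride transfer from the amine. Diethylamine may intercept the aroylpalladium. Alkynylation may occur without uptake of CO and be followed by furan closure.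
   - Fallback (sets out from 10 and 14, returns at 18): C4 is brought in as a formyl carbon on the alkyne, and C4a–C4 is made by a polar organometallic addition instead of catalysis. Alkyne 14 would be deprotonated with n-BuLi (THF, −78 °C) to {[4-(benzyloxy)-3,5-dimethoxyphenyl]ethynyl}lithium F1 and formylated with DMF to 3-[4-(benzyloxy)-3,5-dimethoxyphenyl]prop-2-ynal F2. Iodophenol 10 would be deprotonated with MeMgCl·LiCl and then subjected to iodine–magnesium exchange with i-PrMgCl·LiCl, giving chloromagnesium 3-(benzyloxy)-2-(chloromagnesio)-4,5,6-trimethoxyphenolate F3. Addition of F3 to F2 should give racemic 3-(benzyloxy)-2-{3-[4-(benzyloxy)-3,5-dimethoxyphenyl]-1-hydroxyprop-2-yn-1-yl}-4,5,6-trimethoxyphenol F4. Oxidation of F4 with MnO2 (CH2Cl2, rt) would deliver ynone 16. Warming 16 with Et2NH in EtOH would take it through enaminone 17 to 18 by the same ring closure as in the main route.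

2. Step 5.
   - What may go wrong: the iodonium source may oxidise the para-methoxyphenol to a quinone in competition with substitution, and iodine may be lost again by protodeiodination on contact with acid.
   - Fallback (sets out from 9, returns at 10): the C–I bond is made from a carbanion rather than by electrophilic substitution. Phenol 9 would be converted with MOMCl and i-Pr2NEt (CH2Cl2) into 1-(benzyloxy)-2,3,4-trimethoxy-5-(methoxymethoxy)benzene F5. Directed ortho-lithiation (n-BuLi, THF, −20 °C) at the C–H flanked by OMOM and OBn should give [2-(benzyloxy)-3,4,5-trimethoxy-6-(methoxymethoxy)phenyl]lithium F6. Quenching with I2 would give 1-(benzyloxy)-2-iodo-4,5,6-trimethoxy-3-(methoxymethoxy)benzene F7, and catalytic HCl in MeOH would remove the acetal to give 10.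

3. Step 2.
   - What may go wrong: both bromines may exchange. Alternatively, a proton may transfer from the C–H between the two bromines of unreacted 2 to aryllithium 3, with ensuing migration of bromine, which would erode the substitution pattern.
   - Fallback (sets out from 1, returns at 5, and also bypasses step 1): the first extra oxygen comes from an aldehyde by Baeyer–Villiger oxidation. Vilsmeier–Haack formylation of 1 (POCl3, DMF, 80 °C) would give 2,3,4-trimethoxybenzaldehyde F8. Bromination (Br2, NaOAc, AcOH) should go to C5, where the ortho effect of 4-OMe, the para effect of 2-OMe and the meta effect of the aldehyde coincide, giving 5-bromo-2,3,4-trimethoxybenzaldehyde F9. mCPBA (CH2Cl2) would convert F9 into 5-bromo-2,3,4-trimethoxyphenyl formate F10, and K2CO3 in MeOH would release 5.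

**Further compounds**
F1 | step 8 | {[4-(benzyloxy)-3,5-dimethoxyphenyl]ethynyl}lithium | [Li]C#Cc1cc(OC)c(OCc2ccccc2)c(OC)c1
F2 | step 8 | 3-[4-(benzyloxy)-3,5-dimethoxyphenyl]prop-2-ynal | O=CC#Cc1cc(OC)c(OCc2ccccc2)c(OC)c1
F3 | step 8 | chloromagnesium 3-(benzyloxy)-2-(chloromagnesio)-4,5,6-trimethoxyphenolate | COc1c(O[Mg]Cl)c([Mg]Cl)c(OCc2ccccc2)c(OC)c1OC
F4 | step 8 | 3-(benzyloxy)-2-{3-[4-(benzyloxy)-3,5-dimethoxyphenyl]-1-hydroxyprop-2-yn-1-yl}-4,5,6-trimethoxyphenol (racemic) | COc1c(O)c(C(O)C#Cc2cc(OC)c(OCc3ccccc3)c(OC)c2)c(OCc2ccccc2)c(OC)c1OC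
F5 | step 5 | 1-(benzyloxy)-2,3,4-trimethoxy-5-(methoxymethoxy)benzene | COCOc1cc(OCc2ccccc2)c(OC)c(OC)c1OC
F6 | step 5 | [2-(benzyloxy)-3,4,5-trimethoxy-6-(methoxymethoxy)phenyl]lithium | COCOc1c([Li])c(OCc2ccccc2)c(OC)c(OC)c1OC
F7 | step 5 | 1-(benzyloxy)-2-iodo-4,5,6-trimethoxy-3-(methoxymethoxy)benzene | COCOc1c(I)c(OCc2ccccc2)c(OC)c(OC)c1OC
F8 | step 2 | 2,3,4-trimethoxybenzaldehyde | COc1ccc(C=O)c(OC)c1OC
F9 | step 2 | 5-bromo-2,3,4-trimethoxybenzaldehyde | COc1c(Br)cc(C=O)c(OC)c1OC
F10 | step 2 | 5-bromo-2,3,4-trimethoxyphenyl formate | COc1c(Br)cc(OC=O)c(OC)c1OC
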